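## Retrosynthetic overview

- Locants (3,7-dioxabicyclo[3.3.0]octane): C1 (C–OH), C2 (CH–Ar), O3, C4, C5 (CH), C6 (CH–Ar), O7, C8; ring A = C1/C5/C6/O7/C8, ring B = C1/C2/O3/C4/C5; Ar = 3,4-dimethoxyphenyl.
- Key disconnection: C1–C5 (the bond common to rings A and B) together with C6–O7, back to the acyclic ketone ArCH(OCH2CH=CHAr)–CO–CH2OSiEt3, whose only stereocenter is C2. Forward, a Lewis acid makes C1–C5 (ring B) and O7 then closes onto the C6 cation (ring A) in the same flask. This is a polar copy of furofuran biogenesis (β–β′ C–C coupling, then capture of a quinone methide by a primary oxygen).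
- Enabling feature: the para-methoxy group of the aryl ring on C6 stabilises a benzylic cation at C6, so a C5=C6 styrene is nucleophilic at C5. C1 is a tertiary carbinol between C2–O3 and C8–O7, i.e. a latent electrophilic 1,3-dioxygenated ketone. Because C1–C5 is shared by both five-membered rings, making it through the C2–O3–C4 tether (ring B) brings O7 on C8 within reach of C6 (ring A).
- The styrene is attached last by cross-metathesis of an O-allyl ether with 3,4-dimethoxystyrene; the silyloxymethyl ketone (C1, C8) comes from a methyl ester by methylenation, enol ether oxidation and silylation.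
- C2–O3 and the C2 configuration come from a catalytic asymmetric carbene O–H insertion of an aryl diazoacetate into allyl alcohol.

Key step: step 7

Remark: the sense of induction in step 2 is assumed to follow the precedent of this catalyst class with α-aryl-α-diazoacetates; the ligand antipode that gives the R ether is the one to be used.

## Route

Step 1
Reactants: 1 methyl 2-(3,4-dimethoxyphenyl)acetate
Product: 2 methyl 2-diazo-2-(3,4-dimethoxyphenyl)acetate
Conditions: 4-acetamidobenzenesulfonyl azide, DBU, MeCN, 0 °C → rt
Reagents that add atoms: 4-acetamidobenzenesulfonyl azide, CC(=O)Nc1ccc(cc1)S(=O)(=O)N=[N+]=[N-]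
Why: Regitz diazo transfer: DBU deprotonates the benzylic ester position, the enolate adds to the sulfonyl azide and the adduct fragments to the aryl diazoacetate and the sulfonamide; no stereocenter is formed.

Step 2
Reactants: 2 methyl 2-diazo-2-(3,4-dimethoxyphenyl)acetate; 3 prop-2-en-1-ol
Product: 4 methyl (2R)-2-(3,4-dimethoxyphenyl)-2-(prop-2-en-1-yloxy)acetate
Conditions: Fe(ClO4)2·4H2O (5 mol %), phenyl-substituted spiro-bisoxazoline ligand (6 mol %, antipode giving R), sodium tetrakis[3,5-bis(trifluoromethyl)phenyl]borate (6 mol %), CHCl3, 40 °C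
Reagents that add atoms: none
Why: Catalytic asymmetric carbene O–H insertion: the alcohol oxygen adds to the iron carbene derived from 2 and the chiral spiro-bisoxazoline complex controls the proton shift of the metal-bound ylide, which sets the benzylic center (later C2) as R; primary and allylic alcohols are substrates of this catalyst class and O–H insertion outruns cyclopropanation.

Step 3
Reactants: 4 methyl (2R)-2-(3,4-dimethoxyphenyl)-2-(prop-2-en-1-yloxy)acetate
Product: 5 4-[(1R)-2-methoxy-1-(prop-2-en-1-yloxy)prop-2-en-1-yl]-1,2-dimethoxybenzene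
Conditions: Cp2Ti(μ-Cl)(μ-CH2)AlMe2 (Tebbe reagent), pyridine (cat.), THF–toluene, −40 → 0 °C; aq. NaOH
Reagents that add atoms: Tebbe reagent, C[Al-]1(C)C[Ti]([Cl+]1)(C1C=CC=C1)C1C=CC=C1
Why: Tebbe methylenation: the titanium methylidene converts the ester carbonyl into the methyl enol ether through an oxatitanacyclobutane under non-basic conditions, so the α-aryl α-alkoxy center is not enolised, and at low temperature the terminal alkene is left alone.

Step 4
Reactants: 5 4-[(1R)-2-methoxy-1-(prop-2-en-1-yloxy)prop-2-en-1-yl]-1,2-dimethoxybenzene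
Product: 7 (1R)-1-(3,4-dimethoxyphenyl)-3-hydroxy-1-(prop-2-en-1-yloxy)propan-2-one, via methoxy oxirane 6 (not isolated)
Conditions: dimethyldioxirane (acetone solution, 1.05 equiv), CH2Cl2, −78 → −20 °C; then H2O, pyridinium p-toluenesulfonate (cat.), THF, 0 °C
Reagents that add atoms: dimethyldioxirane, CC1(C)OO1; water, O
Why: Rubottom-type oxidation of an enol ether: dimethyldioxirane epoxidises the electron-rich 1,1-disubstituted enol ether much faster than the monosubstituted allyl ether, and buffered hydrolysis opens the 2-methoxyoxirane to the α′-hydroxy ketone with loss of methanol; the oxirane center formed in passing is destroyed and the benzylic center is untouched.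

Step 5
Reactants: 7 (1R)-1-(3,4-dimethoxyphenyl)-3-hydroxy-1-(prop-2-en-1-yloxy)propan-2-one
Product: 8 (1R)-1-(3,4-dimethoxyphenyl)-1-(prop-2-en-1-yloxy)-3-(triethylsilyloxy)propan-2-one
Conditions: Et3SiCl, imidazole, CH2Cl2, 0 °C
Reagents that add atoms: chlorotriethylsilane, CC[Si](Cl)(CC)CC
Why: Standard silylation of the primary alcohol with a silyl chloride and imidazole, mild enough not to enolise the ketone towards the benzylic center.

Step 6
Reactants: 8 (1R)-1-(3,4-dimethoxyphenyl)-1-(prop-2-en-1-yloxy)-3-(triethylsilyloxy)propan-2-one; 9 4-ethenyl-1,2-dimethoxybenzene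
Product: 10 (1R)-1-(3,4-dimethoxyphenyl)-1-{[(2E)-3-(3,4-dimethoxyphenyl)prop-2-en-1-yl]oxy}-3-(triethylsilyloxy)propan-2-one
Conditions: 9 (3 equiv), second-generation Grubbs catalyst (H2IMes)(PCy3)Cl2Ru=CHPh (5 mol %), CH2Cl2, 40 °C
Reagents that add atoms: none
Why: Olefin cross-metathesis of the terminal allyl ether with an excess of the styrene should give the conjugated 1,2-disubstituted alkene with E geometry under thermodynamic control, driven by loss of ethene.

Step 7
Reactants: 10 (1R)-1-(3,4-dimethoxyphenyl)-1-{[(2E)-3-(3,4-dimethoxyphenyl)prop-2-en-1-yl]oxy}-3-(triethylsilyloxy)propan-2-one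
Product: 12 isogmelinol, via O-triethylsilyl isogmelinol 11 (not isolated)
Conditions: SnCl4 (30 mol %), 2,6-di-tert-butyl-4-methylpyridine (40 mol %), CH2Cl2, −78 → −40 °C; aq. NaHCO3; then HF·pyridine, THF, 0 °C
Reagents that add atoms: none
Why: Proposed new method: SnCl4 activates the C1 ketone, the C5=C6 styrene attacks C1 through C5 (Prins addition) to give a C1 stannyloxy / C6 para-methoxybenzylic (quinone-methide-type) cation, the silyl ether oxygen O7 captures C6, and the silyl group shifts from the resulting oxonium to the C1 oxygen (1,4 O-to-O), which releases SnCl4 and gives silyl ether 11, cleaved by HF·pyridine; the closest known reaction is the Lewis acid promoted formal [3+2] annulation of α-silyloxy aldehydes with electron-rich styrenes to 5-aryltetrahydrofuran-3-ols, extended here to a ketone whose alkene is tethered through C2–O3–C4. Ring B closes by 5-exo-trig attack of C5 on the carbonyl carbon C1 (exo with respect to both π-bonds) and ring A by 5-exo-trig capture of the C6 cation by O7. C5 is set relative to C2 by an envelope transition state with the C2 aryl group pseudo-equatorial, which places the C6 branch trans to it; C1 is set by the ring-fusion constraint, since only the adduct with C8 cis to C6 on ring B can close ring A, whereas the other adduct should return to 10 by retro-Prins (Grob-type) fragmentation, so the step is stereoconvergent at C1/C5 and independent of alkene geometry once the cation has formed. C6 is set in the ether closure, O7 adding to the face of the cation that leaves the aryl group on the convex face, trans to the C5–C4 bond. The step needs chemoselectivity for O7 capture (five-membered ring) over capture by the C1 oxygen (oxetane, then carbonyl–olefin metathesis) and over ionisation of the cinnamylic C4–O3 bond; the first is secured by ring size and the adjacent silyloxymethyl group, the second by the inductive deactivation of O3 by the neighbouring carbonyl, the low temperature and the hindered pyridine that removes adventitious protons.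

## Compound list

1 | methyl 2-(3,4-dimethoxyphenyl)acetate | COC(=O)Cc1ccc(OC)c(OC)c1 | starting material
2 | methyl 2-diazo-2-(3,4-dimethoxyphenyl)acetate | COC(=O)C(=[N+]=[N-])c1ccc(OC)c(OC)c1 | intermediate
3 | prop-2-en-1-ol (allyl alcohol) | OCC=C | starting material
4 | methyl (2R)-2-(3,4-dimethoxyphenyl)-2-(prop-2-en-1-yloxy)acetate | COc1ccc(cc1OC)[C@@H](OCC=C)C(=O)OC | intermediate
5 | 4-[(1R)-2-methoxy-1-(prop-2-en-1-yloxy)prop-2-en-1-yl]-1,2-dimethoxybenzene | COc1ccc(cc1OC)[C@@H](OCC=C)C(OC)=C | intermediate
6 | 2-[(R)-(3,4-dimethoxyphenyl)(prop-2-en-1-yloxy)methyl]-2-methoxyoxirane (both epimers at the oxirane carbon) | COc1ccc(cc1OC)[C@@H](OCC=C)C1(OC)CO1 | intermediate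
7 | (1R)-1-(3,4-dimethoxyphenyl)-3-hydroxy-1-(prop-2-en-1-yloxy)propan-2-one | COc1ccc(cc1OC)[C@@H](OCC=C)C(=O)CO | intermediate
8 | (1R)-1-(3,4-dimethoxyphenyl)-1-(prop-2-en-1-yloxy)-3-(triethylsilyloxy)propan-2-one | COc1ccc(cc1OC)[C@@H](OCC=C)C(=O)CO[Si](CC)(CC)CC | intermediate
9 | 4-ethenyl-1,2-dimethoxybenzene (3,4-dimethoxystyrene) | C=Cc1ccc(OC)c(OC)c1 | starting material
10 | (1R)-1-(3,4-dimethoxyphenyl)-1-{[(2E)-3-(3,4-dimethoxyphenyl)prop-2-en-1-yl]oxy}-3-(triethylsilyloxy)propan-2-one | COc1ccc(cc1OC)[C@@H](OC/C=C/c1ccc(OC)c(OC)c1)C(=O)CO[Si](CC)(CC)CC | intermediate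
11 | (1S,2R,5R,6S)-2,6-bis(3,4-dimethoxyphenyl)-1-(triethylsilyloxy)-3,7-dioxabicyclo[3.3.0]octane (O-triethylsilyl isogmelinol) | COc1ccc([C@H]2OC[C@]3(O[Si](CC)(CC)CC)[C@@H](c4ccc(OC)c(OC)c4)OC[C@H]23)cc1OC | intermediate
12 | isogmelinol, (1S,2R,5R,6S)-2,6-bis(3,4-dimethoxyphenyl)-3,7-dioxabicyclo[3.3.0]octan-1-ol (cis-fused; both aryl groups on the convex face, cis to C1–OH and C5–H) | COc1ccc([C@H]2OC[C@]3(O)[C@@H](c4ccc(OC)c(OC)c4)OC[C@H]23)cc1OC | target

## Step count and risks

Total step count: 7. Longest linear sequence: 7 steps (1 → 12).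

Steps most likely to fail:

1. Step 7. What may go wrong: ionisation of the cinnamylic C4–O3 ether by the Lewis acid, capture of the C6 cation by the C1 oxygen followed by carbonyl–olefin metathesis, or insufficient facial control by C2. Fallback (known radical chemistry, sets out from 10, rejoins at 12): SmI2/HMPA/t-BuOH in THF at −78 °C generates the C1 ketyl, which closes ring B by 5-exo-trig addition to C5 (the same C1–C5 bond), with the ketyl oxygen anti to the alkene and the C2 aryl group pseudo-equatorial. The benzylic radical is reduced and protonated, which should give (2R,3S,4S)-2-(3,4-dimethoxyphenyl)-4-(3,4-dimethoxybenzyl)-3-[(triethylsilyloxy)methyl]oxolan-3-ol F1. HF·pyridine frees (2R,3S,4S)-2-(3,4-dimethoxyphenyl)-4-(3,4-dimethoxybenzyl)-3-(hydroxymethyl)oxolan-3-ol F2. DDQ in CH2Cl2 then oxidises the 3,4-dimethoxybenzylic CH2 to the quinone-methide-type cation, which the primary hydroxyl captures to close ring A and give 12.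

2. Step 2. What may go wrong: erosion of enantioselectivity with the electron-rich aryl carbene, carbene dimerisation, or cyclopropanation of the allyl group. Fallback (sets out from 2, rejoins at 4): dimethyldioxirane oxidises the diazo group to the ketone, methyl 2-(3,4-dimethoxyphenyl)-2-oxoacetate F3. Asymmetric transfer hydrogenation with RuCl(TsDPEN)(p-cymene) (antipode giving the R alcohol) and HCO2H–Et3N gives methyl (2R)-2-(3,4-dimethoxyphenyl)-2-hydroxyacetate F4. O-Allylation with allyl bromide and Ag2O (Et2O, dark), which avoids enolate formation, gives 4.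

3. Step 4. What may go wrong: hydrolysis of the acid-labile enol ether to the methyl ketone before oxidation, over-oxidation at the allyl ether or the arene, or epimerisation of the benzylic center during hydrolysis. Fallback (sets out from 4, bypasses 5 and 6, rejoins at 7): MeNHOMe·HCl and i-PrMgCl (THF, −20 °C) convert the ester into (2R)-2-(3,4-dimethoxyphenyl)-N-methoxy-N-methyl-2-(prop-2-en-1-yloxy)acetamide F5. Addition of the lithium reagent generated from tributyl[(methoxymethoxy)methyl]stannane and n-BuLi (THF, −78 °C) gives (1R)-1-(3,4-dimethoxyphenyl)-3-(methoxymethoxy)-1-(prop-2-en-1-yloxy)propan-2-one F6. Acetal cleavage with HCl in MeOH then gives 7.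

## Further compounds

F1 | step 7 | (2R,3S,4S)-2-(3,4-dimethoxyphenyl)-4-(3,4-dimethoxybenzyl)-3-[(triethylsilyloxy)methyl]oxolan-3-ol | COc1ccc(C[C@H]2CO[C@H](c3ccc(OC)c(OC)c3)[C@@]2(O)CO[Si](CC)(CC)CC)cc1OC
F2 | step 7 | (2R,3S,4S)-2-(3,4-dimethoxyphenyl)-4-(3,4-dimethoxybenzyl)-3-(hydroxymethyl)oxolan-3-ol | COc1ccc(C[C@H]2CO[C@H](c3ccc(OC)c(OC)c3)[C@@]2(O)CO)cc1OC
F3 | step 2 | methyl 2-(3,4-dimethoxyphenyl)-2-oxoacetate | COC(=O)C(=O)c1ccc(OC)c(OC)c1
F4 | step 2 | methyl (2R)-2-(3,4-dimethoxyphenyl)-2-hydroxyacetate | COc1ccc(cc1OC)[C@@H](O)C(=O)OC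
F5 | step 4 | (2R)-2-(3,4-dimethoxyphenyl)-N-methoxy-N-methyl-2-(prop-2-en-1-yloxy)acetamide | COc1ccc(cc1OC)[C@@H](OCC=C)C(=O)N(C)OC
F6 | step 4 | (1R)-1-(3,4-dimethoxyphenyl)-3-(methoxymethoxy)-1-(prop-2-en-1-yloxy)propan-2-one | COc1ccc(cc1OC)[C@@H](OCC=C)C(=O)COCOC
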